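**Numbering used throughout.** The five-carbon chain is C1–C5: C1 is bonded to ring A (the benzaldehyde ring), C3 is the carbinol carbon, C4=C5 is the double bond, and C5 is bonded to ring B (the hydroquinone ring). TIPS = triisopropylsilyl.

## The problem

- The target consists of two arenes joined by the chain C1–C5. Ring A is a pentasubstituted salicylaldehyde and ring B is a 2-substituted hydroquinone. The only stereocenter is C3, a tertiary alcohol, which the SMILES defines as (S), and the C4=C5 bond is (E).
- Ring A is not the difficulty. Without its formyl group it is a 4-substituted 3,5-dimethylphenol with a mirror plane through C–OH and C–C1, so its two ortho positions are equivalent and one formylation can give only one isomer.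
- The difficulty is C3. Its two saturated substituents, CH3 and the C2 methylene, differ by very little, so face selection at a methyl ketone or at a 1,1-disubstituted alkene is poorly founded. No second stereocenter exists to relay control.
- The C3–O bond is tertiary, allylic and, through C4=C5, conjugated to the ortho oxygen of ring B. Acid ionises it, leading to racemisation, 1,3-shift of oxygen or closure to a 2H-chromene through the ring B ortho hydroxyl.
- The free hydroquinone is oxidised easily, and the salicylaldehyde does not tolerate hydride, carbanions or peroxide. The last steps must therefore be neutral or weakly basic and non-oxidising.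
- The feature that opens the key step: C3 carries the C4=C5 alkene conjugated with ring B, and C2 can be delivered as the inner carbon of a vinyl group. With C2 removed, C3 is the carbinol carbon of a secondary allylic alcohol, where the choice is methyl against alkenyl and is easy to make. Its C3–H is allylic and α to oxygen, so a carbamate can be lithiated there and C2 brought in from boron by a stereospecific 1,2-shift. The easy secondary centre thus becomes the hard tertiary one.

## Retrosynthesis

**16 to 15.** Only the two O–Si bonds on ring B are cut. Triisopropylsilyl ethers survive sec-butyllithium, 9-BBN and aqueous carbonate, and they leave with buffered fluoride, the one kind of deprotection the C3 carbinol should tolerate. Ring A and the C3 hydroxyl are never protected.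

**15 to 11 and 13.** The C1–aryl bond to ring A is cut. This sp3–sp2 bond comes from the terminal vinyl group of dienol 11 by hydroboration to alkylborane 14 and coupling with aryl iodide 13. Ring A then arrives complete, with phenol and aldehyde free. Cutting C1–C2 or C2–C3 here would require a benzylic organometal and a protected ring A. The forward reaction must hydroborate the monosubstituted alkene and leave the conjugated C4=C5 bond, and it must tolerate the tertiary alcohol.

**13 to 12.** The aryl–CHO bond is cut. Ortho-formylation of the symmetric iodophenol 12 is unambiguous for the symmetry reason given above, so no directing or blocking group is needed.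

**11 to 6 and 7 (key disconnection).** The C2–C3 bond is cut. The vinyl group of boronic ester 7 is transferred to C3 of the lithiated carbamate 8 through boronate complex 9 and the tertiary allylic boronic ester 10. Oxidation of 10 gives 11.
- Against the C3–C4 cut (alkenyl metal plus methyl ketone) and the C3–CH3 cut, this cut needs no reagent to distinguish CH3 from C2. The configuration is copied from carbamate 6.
- The precursor 6 has one arene and a secondary stereocenter. The product 11 has the tertiary carbinol and both two-carbon arms in place.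
- The forward reaction must borylate at C3 and not at C5, and must keep the configuration and the (E) geometry of 8.

**6 to 5 to 4 to 2 to 1.** The C–O carbamate bond, the carbinol C–H bond, the C3=C4 bond of the enone and the two O–Si bonds are cut in turn.
- Carbamate 6 comes from (R)-allylic alcohol 5.
- Alcohol 5 comes from enone 4 by oxazaborolidine-catalysed reduction, which has to tell methyl from an (E)-alkenyl group.
- Enone 4 comes from aldehyde 2 and the stabilised ylide 3, which fixes the (E) geometry.
- Aldehyde 2 comes from commercial 2,5-dihydroxybenzaldehyde 1 by silylation.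

## Roads not taken

**Alternative 1:** The most obvious cut is C3–C4. The alkenyl metal would be made from alkyne A2 by hydrozirconation with Cp2Zr(H)Cl and transmetalation with Me2Zn. It would add to methyl ketone A1 under a chiral titanium catalyst.
- The carbonyl group of A1 lies between CH3 and a CH2CH2Ar chain, two unbranched sp3 groups. Catalyst control therefore rests on one methylene of size difference, and the ketone is enolisable.
- Ring A has to be protected and cannot carry its aldehyde. A protection, a selective deprotection and a late formylation would be added.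
- The chosen plan makes the same kind of choice on enone 4, where the groups are methyl and alkenyl, and then transfers it stereospecifically.

**Alternative 2:** Ring B is attached last by a Heck reaction of aryl iodide A6 with vinyl carbinol A5. A5 would come from allylic alcohol A3 by Sharpless asymmetric epoxidation (L-(+)-diethyl tartrate) to epoxy alcohol A4, conversion to the iodide and reductive opening with zinc.
- Five operations (olefination, reduction, epoxidation, iodination, zinc) are spent on one stereocenter.
- The trisubstituted alkene of A3 must be geometrically pure, because the (E) and (Z) isomers give opposite configurations at C3.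
- Ring A again travels protected and is formylated late.
- The chosen route needs only a disubstituted (E) alkene from a stabilised ylide and reaches the tertiary centre two steps after the reduction.

**Alternative 3:** Both arms of C3 are two carbons long and both can come from vinyl groups, so the chain is hidden in achiral 3-methylpenta-1,4-dien-3-ol A7. A Heck reaction of A7 with A6 under a chiral palladium catalyst, selecting one of the two enantiotopic vinyl groups, would give dienol 11 in one step.
- This is the shortest route on paper.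
- The catalyst would have to choose between two vinyl groups on an acyclic carbinol whose remaining substituents are CH3 and OH, and the new stereocenter lies outside the reacting alkene.
- No closely related catalyst control can be cited, and double arylation competes.
- The chosen plan keeps the two-vinyl logic and the same endgame, but takes the configuration of 11 from a stereospecific rearrangement.

Key step: step 5

## Route

Step 1
Reactants: 1 2,5-dihydroxybenzaldehyde
Product: 2 2,5-bis(triisopropylsilyloxy)benzaldehyde
Conditions: TIPSCl, imidazole, DMF, 40 °C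
Reagents that add atoms: triisopropylsilyl chloride, CC(C)[Si](Cl)(C(C)C)C(C)C
Why: Standard silylation of phenols; gentle warming should also silylate the hydrogen-bonded ortho hydroxyl, and the bulky silyl ethers are chosen to survive sec-butyllithium and aqueous base later.

Step 2
Reactants: 2 2,5-bis(triisopropylsilyloxy)benzaldehyde; 3 1-(triphenyl-λ5-phosphanylidene)propan-2-one
Product: 4 (3E)-4-[2,5-bis(triisopropylsilyloxy)phenyl]but-3-en-2-one
Conditions: toluene, 100 °C
Reagents that add atoms: none
Why: Wittig reaction of a stabilised ylide, which should give the (E)-enone under neutral conditions that leave the aryl silyl ethers intact.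

Step 3
Reactants: 4 (3E)-4-[2,5-bis(triisopropylsilyloxy)phenyl]but-3-en-2-one
Product: 5 (2R,3E)-4-[2,5-bis(triisopropylsilyloxy)phenyl]but-3-en-2-ol
Conditions: (S)-2-methyl-CBS-oxazaborolidine (cat.), catecholborane, toluene, −78 °C
Reagents that add atoms: none
Why: Corey–Bakshi–Shibata reduction; the alkenyl group acts as the large and methyl as the small substituent, so the (S)-catalyst should deliver hydride to the face that gives the (R)-carbinol, and catecholborane at low temperature should avoid conjugate reduction.

Step 4
Reactants: 5 (2R,3E)-4-[2,5-bis(triisopropylsilyloxy)phenyl]but-3-en-2-ol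
Product: 6 (2R,3E)-4-[2,5-bis(triisopropylsilyloxy)phenyl]but-3-en-2-yl N,N-diisopropylcarbamate
Conditions: NaH, THF, 0 °C; iPr2NC(O)Cl, 0 to 50 °C
Reagents that add atoms: N,N-diisopropylcarbamoyl chloride, CC(C)N(C(C)C)C(Cl)=O
Why: O-Carbamoylation of the sodium alkoxide under basic conditions; the C–O bond at the stereocenter is not touched, so the configuration is retained and the cinnamyl-type alcohol is never exposed to acid.

Step 5
Reactants: 6 (2R,3E)-4-[2,5-bis(triisopropylsilyloxy)phenyl]but-3-en-2-yl N,N-diisopropylcarbamate; 7 4,4,5,5-tetramethyl-2-vinyl-1,3,2-dioxaborolane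
Product: 11 (1E,3S)-1-[2,5-bis(triisopropylsilyloxy)phenyl]-3-methylpenta-1,4-dien-3-ol, via lithiated carbamate 8 (not isolated), via vinylboronate complex 9 (not isolated), via tertiary allylic boronic ester 10 (not isolated)
Conditions: sBuLi, TMEDA, Et2O, −78 °C; 7, −78 °C to rt; then NaOH, H2O2, THF/H2O, 0 °C
Reagents that add atoms: hydrogen peroxide, OO; sec-butyllithium, [Li]C(C)CC (lithium of 8 and 9 only)
Why: The closest known reaction type is the lithiation–borylation of a secondary allylic carbamate (carbamate-directed α-deprotonation, boronate formation, Matteson-type 1,2-metallate rearrangement) followed by oxidation of the C–B bond, applied here to a member of the class with an aryl group on the far alkene carbon. sBuLi/TMEDA should remove the C3–H, which is allylic and α to the carbamate oxygen, with retention to give 8, in which lithium is held at C3 by the carbamate carbonyl. Boronic ester 7 should be attacked from the lithium-bearing face (retention) to give 9; on warming, the vinyl group shifts from boron to C3 anti to the departing carbamate (inversion) to give 10, and alkaline peroxide replaces boron by hydroxyl with retention, so that (R)-6 should give (S)-11. No ring is closed. The new stereocenter is thus controlled only by the configuration of 6 set in step 3 and not by the small difference between CH3 and C2. The step needs borylation at C3 and not at the benzylic C5, which the lithium–carbamate chelate and the neighbouring ortho silyloxy group should secure. It needs configurational and (E)-geometric stability of 8, which −78 °C, a short lithiation time and ether as solvent should secure, and it needs migration of vinyl and not of a pinacol oxygen, which is the normal behaviour of such boronate complexes. Oxidation in the same flask consumes the bis-allylic boronic ester 10 before a 1,3-shift of boron can occur.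

Step 6
Reactants: 12 4-iodo-3,5-dimethylphenol
Product: 13 6-hydroxy-3-iodo-2,4-dimethylbenzaldehyde
Conditions: MgCl2, Et3N, (CH2O)n, MeCN, reflux
Reagents that add atoms: formaldehyde (from paraformaldehyde), C=O
Why: Magnesium-mediated ortho-formylation of a phenol (Casnati–Skattebøl): the magnesium phenoxide directs formaldehyde to the ortho carbon and a second formaldehyde oxidises the benzylic alkoxide; the two ortho positions of 12 are equivalent by symmetry, so only one monoaldehyde can form, and its magnesium chelate should resist a second formylation.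

Step 7
Reactants: 11 (1E,3S)-1-[2,5-bis(triisopropylsilyloxy)phenyl]-3-methylpenta-1,4-dien-3-ol; 13 6-hydroxy-3-iodo-2,4-dimethylbenzaldehyde
Product: 15 3-[(3S,4E)-5-[2,5-bis(triisopropylsilyloxy)phenyl]-3-hydroxy-3-methylpent-4-en-1-yl]-6-hydroxy-2,4-dimethylbenzaldehyde, via alkylborane 14 (not isolated)
Conditions: 9-BBN dimer (excess), THF, 0 °C to rt; H2O; then 13, PdCl2(dppf), AsPh3, Cs2CO3, DMF/THF/H2O, rt to 45 °C
Reagents that add atoms: 9-borabicyclo[3.3.1]nonane, B1C2CCCC1CCC2 (boron group of 14 only)
Why: Hydroboration followed by B-alkyl Suzuki–Miyaura coupling; 9-BBN should add to the monosubstituted vinyl group and leave the hindered, conjugated C4=C5 bond, excess B–H is destroyed with water before aldehyde 13 is added, and the iodide is chosen so that oxidative addition between the two ortho methyl groups proceeds near room temperature in a basic medium that does not ionise the C3–O bond. C3 is not involved and keeps its configuration.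

Step 8
Reactants: 15 3-[(3S,4E)-5-[2,5-bis(triisopropylsilyloxy)phenyl]-3-hydroxy-3-methylpent-4-en-1-yl]-6-hydroxy-2,4-dimethylbenzaldehyde
Product: 16 3-[(3S,4E)-5-(2,5-dihydroxyphenyl)-3-hydroxy-3-methylpent-4-en-1-yl]-6-hydroxy-2,4-dimethylbenzaldehyde
Conditions: Bu4NF, AcOH, THF, 0 °C, argon
Reagents that add atoms: none
Why: Fluoride cleavage of aryl silyl ethers; acetic acid protonates each phenoxide as it forms, so the medium stays near neutral, which should spare the tertiary allylic alcohol, the aldehyde and the hydroquinone.

## Compound list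

1 | 2,5-dihydroxybenzaldehyde | O=Cc1cc(O)ccc1O | starting material
2 | 2,5-bis(triisopropylsilyloxy)benzaldehyde | O=Cc1cc(O[Si](C(C)C)(C(C)C)C(C)C)ccc1O[Si](C(C)C)(C(C)C)C(C)C | intermediate
3 | 1-(triphenyl-λ5-phosphanylidene)propan-2-one | CC(=O)C=P(c1ccccc1)(c1ccccc1)c1ccccc1 | starting material
4 | (3E)-4-[2,5-bis(triisopropylsilyloxy)phenyl]but-3-en-2-one | CC(=O)/C=C/c1cc(O[Si](C(C)C)(C(C)C)C(C)C)ccc1O[Si](C(C)C)(C(C)C)C(C)C | intermediate
5 | (2R,3E)-4-[2,5-bis(triisopropylsilyloxy)phenyl]but-3-en-2-ol | C[C@@H](O)/C=C/c1cc(O[Si](C(C)C)(C(C)C)C(C)C)ccc1O[Si](C(C)C)(C(C)C)C(C)C | intermediate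
6 | (2R,3E)-4-[2,5-bis(triisopropylsilyloxy)phenyl]but-3-en-2-yl N,N-diisopropylcarbamate | C[C@@H](OC(=O)N(C(C)C)C(C)C)/C=C/c1cc(O[Si](C(C)C)(C(C)C)C(C)C)ccc1O[Si](C(C)C)(C(C)C)C(C)C | intermediate
7 | 4,4,5,5-tetramethyl-2-vinyl-1,3,2-dioxaborolane | C=CB1OC(C)(C)C(C)(C)O1 | starting material
8 | {(3E)-4-[2,5-bis(triisopropylsilyloxy)phenyl]-2-(N,N-diisopropylcarbamoyloxy)but-3-en-2-yl}lithium, lithium in the place of the former C–H | C[C@@]([Li])(OC(=O)N(C(C)C)C(C)C)/C=C/c1cc(O[Si](C(C)C)(C(C)C)C(C)C)ccc1O[Si](C(C)C)(C(C)C)C(C)C | intermediate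
9 | lithium {(3E)-4-[2,5-bis(triisopropylsilyloxy)phenyl]-2-(N,N-diisopropylcarbamoyloxy)but-3-en-2-yl}(ethenyl)(pinacolato)borate | [Li+].C[C@@]([B-]1(C=C)OC(C)(C)C(C)(C)O1)(OC(=O)N(C(C)C)C(C)C)/C=C/c1cc(O[Si](C(C)C)(C(C)C)C(C)C)ccc1O[Si](C(C)C)(C(C)C)C(C)C | intermediate
10 | 2-[(1E,3R)-1-[2,5-bis(triisopropylsilyloxy)phenyl]-3-methylpenta-1,4-dien-3-yl]-4,4,5,5-tetramethyl-1,3,2-dioxaborolane | C=C[C@](C)(B1OC(C)(C)C(C)(C)O1)/C=C/c1cc(O[Si](C(C)C)(C(C)C)C(C)C)ccc1O[Si](C(C)C)(C(C)C)C(C)C | intermediate
11 | (1E,3S)-1-[2,5-bis(triisopropylsilyloxy)phenyl]-3-methylpenta-1,4-dien-3-ol | C=C[C@](C)(O)/C=C/c1cc(O[Si](C(C)C)(C(C)C)C(C)C)ccc1O[Si](C(C)C)(C(C)C)C(C)C | intermediate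
12 | 4-iodo-3,5-dimethylphenol | Cc1cc(O)cc(C)c1I | starting material
13 | 6-hydroxy-3-iodo-2,4-dimethylbenzaldehyde | Cc1cc(O)c(C=O)c(C)c1I | intermediate
14 | (1E,3S)-1-[2,5-bis(triisopropylsilyloxy)phenyl]-5-(9-borabicyclo[3.3.1]nonan-9-yl)-3-methylpent-1-en-3-ol | B1(CC[C@](C)(O)/C=C/c3cc(O[Si](C(C)C)(C(C)C)C(C)C)ccc3O[Si](C(C)C)(C(C)C)C(C)C)C2CCCC1CCC2 | intermediate
15 | 3-[(3S,4E)-5-[2,5-bis(triisopropylsilyloxy)phenyl]-3-hydroxy-3-methylpent-4-en-1-yl]-6-hydroxy-2,4-dimethylbenzaldehyde | Cc1cc(O)c(C=O)c(C)c1CC[C@](C)(O)/C=C/c1cc(O[Si](C(C)C)(C(C)C)C(C)C)ccc1O[Si](C(C)C)(C(C)C)C(C)C | intermediate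
16 | 3-[(3S,4E)-5-(2,5-dihydroxyphenyl)-3-hydroxy-3-methylpent-4-en-1-yl]-6-hydroxy-2,4-dimethylbenzaldehyde | Cc1cc(O)c(C=O)c(C)c1CC[C@](C)(O)/C=C/c1cc(O)ccc1O | target

## Step count and least certain steps

Total steps: 8. Longest linear sequence: 7 (steps 1–5, 7, 8). Step 6 is a one-step side branch.

**Step 5 (key step).**
- Most likely failure: borylation at the benzylic C5 end of the delocalised carbanion, or loss of configuration or alkene geometry in it. The aryl group spreads the charge further than in the alkyl-substituted cases for which this reaction type is established. Addition of sBuLi to the styrene and a 1,3-shift of boron before oxidation are further risks.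
- Fallback, from enone 4 back to 11 by epoxidation chemistry:
  - Horner–Wadsworth–Emmons reaction of 4 with triethyl phosphonoacetate and NaH gives ethyl (2E,4E)-5-[2,5-bis(triisopropylsilyloxy)phenyl]-3-methylpenta-2,4-dienoate F1.
  - iBu2AlH reduces it to (2E,4E)-5-[2,5-bis(triisopropylsilyloxy)phenyl]-3-methylpenta-2,4-dien-1-ol F2.
  - Sharpless asymmetric epoxidation (Ti(OiPr)4, D-(−)-diethyl tartrate, tBuOOH, 4 Å molecular sieves, −20 °C) should give [(2R,3R)-3-{(E)-2-[2,5-bis(triisopropylsilyloxy)phenyl]ethenyl}-3-methyloxiran-2-yl]methanol F3.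
  - I2, PPh3 and imidazole convert it into (2S,3R)-3-{(E)-2-[2,5-bis(triisopropylsilyloxy)phenyl]ethenyl}-2-(iodomethyl)-3-methyloxirane F4.
  - Zinc dust in ethanol opens F4 reductively to 11; the C3–O bond is kept throughout.

**Step 7.**
- Most likely failure: slow oxidative addition at the iodide, which lies between two methyl groups and is present as an electron-rich phenoxide. Hydride transfer from boron species to the free aldehyde and boron-assisted ionisation of the allylic C3–O bond by zerovalent palladium are further risks.
- Fallback, from 12 and 6 back to 15, with the C1–aryl bond made before the carbinol exists and no palladium step on it: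
  - 12 is silylated (tert-butyldimethylsilyl chloride, imidazole) to tert-butyl(4-iodo-3,5-dimethylphenoxy)dimethylsilane F5.
  - Vinylation (potassium vinyltrifluoroborate, PdCl2(dppf), Cs2CO3) gives tert-butyl(4-ethenyl-3,5-dimethylphenoxy)dimethylsilane F6.
  - Hydroboration (pinacolborane, [Ir(cod)Cl]2, 1,2-bis(diphenylphosphino)ethane) gives 2-{2-[4-(tert-butyldimethylsilyloxy)-2,6-dimethylphenyl]ethyl}-4,4,5,5-tetramethyl-1,3,2-dioxaborolane F7.
  - Lithiation of 6 as in step 5, borylation with F7 in place of 7, and oxidation should give (1E,3S)-1-[2,5-bis(triisopropylsilyloxy)phenyl]-5-[4-(tert-butyldimethylsilyloxy)-2,6-dimethylphenyl]-3-methylpent-1-en-3-ol F8.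
  - K2CO3 in methanol at 0 °C should cleave the less hindered aryl silyl ether first and give 4-[(3S,4E)-5-[2,5-bis(triisopropylsilyloxy)phenyl]-3-hydroxy-3-methylpent-4-en-1-yl]-3,5-dimethylphenol F9.
  - Formylation of F9 under the conditions of step 6 gives 15.

**Step 3.**
- Most likely failure: reduced facial selectivity because the ortho silyloxy group twists and shields the enone, and competing conjugate reduction.
- Fallback, from 4 back to 5 by a dynamic kinetic resolution:
  - Luche reduction (NaBH4, CeCl3·7H2O, MeOH) gives racemic (E)-4-[2,5-bis(triisopropylsilyloxy)phenyl]but-3-en-2-ol F10.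
  - Acylation with Candida antarctica lipase B and isopropenyl acetate, with (η5-C5Ph5)Ru(CO)2Cl and KOtBu racemising the slower enantiomer, should funnel both enantiomers into (2R,3E)-4-[2,5-bis(triisopropylsilyloxy)phenyl]but-3-en-2-yl acetate F11.
  - iBu2AlH at −78 °C cleaves the acetate to 5.

**Step 8.**
- Most likely failure: expulsion of the C3 hydroxyl through the ring B ortho phenoxide followed by closure to the 2H-chromene, or air oxidation of the hydroquinone during isolation of a product that also carries the aldehyde.
- Fallback, from 11 to 16, with the fluoride step moved ahead of the coupling: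
  - Bu4NF/AcOH converts 11 into 2-[(1E,3S)-3-hydroxy-3-methylpenta-1,4-dien-1-yl]benzene-1,4-diol F12, which is purified before the ring A half is committed.
  - Hydroboration of F12 with enough 9-BBN to cover the three hydroxyl groups and coupling with 13 under the conditions of step 7 then give 16 directly, with no deprotection after the last C–C bond is formed.

## Further compounds

F1 | step 5 | ethyl (2E,4E)-5-[2,5-bis(triisopropylsilyloxy)phenyl]-3-methylpenta-2,4-dienoate | CCOC(=O)/C=C(\C)/C=C/c1cc(O[Si](C(C)C)(C(C)C)C(C)C)ccc1O[Si](C(C)C)(C(C)C)C(C)C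
F2 | step 5 | (2E,4E)-5-[2,5-bis(triisopropylsilyloxy)phenyl]-3-methylpenta-2,4-dien-1-ol | OC/C=C(\C)/C=C/c1cc(O[Si](C(C)C)(C(C)C)C(C)C)ccc1O[Si](C(C)C)(C(C)C)C(C)C
F3 | step 5 | [(2R,3R)-3-{(E)-2-[2,5-bis(triisopropylsilyloxy)phenyl]ethenyl}-3-methyloxiran-2-yl]methanol | OC[C@H]1O[C@]1(C)/C=C/c1cc(O[Si](C(C)C)(C(C)C)C(C)C)ccc1O[Si](C(C)C)(C(C)C)C(C)C
F4 | step 5 | (2S,3R)-3-{(E)-2-[2,5-bis(triisopropylsilyloxy)phenyl]ethenyl}-2-(iodomethyl)-3-methyloxirane | IC[C@H]1O[C@]1(C)/C=C/c1cc(O[Si](C(C)C)(C(C)C)C(C)C)ccc1O[Si](C(C)C)(C(C)C)C(C)C
F5 | step 7 | tert-butyl(4-iodo-3,5-dimethylphenoxy)dimethylsilane | Cc1cc(O[Si](C)(C)C(C)(C)C)cc(C)c1I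
F6 | step 7 | tert-butyl(4-ethenyl-3,5-dimethylphenoxy)dimethylsilane | C=Cc1c(C)cc(O[Si](C)(C)C(C)(C)C)cc1C
F7 | step 7 | 2-{2-[4-(tert-butyldimethylsilyloxy)-2,6-dimethylphenyl]ethyl}-4,4,5,5-tetramethyl-1,3,2-dioxaborolane | Cc1cc(O[Si](C)(C)C(C)(C)C)cc(C)c1CCB1OC(C)(C)C(C)(C)O1
F8 | step 7 | (1E,3S)-1-[2,5-bis(triisopropylsilyloxy)phenyl]-5-[4-(tert-butyldimethylsilyloxy)-2,6-dimethylphenyl]-3-methylpent-1-en-3-ol | Cc1cc(O[Si](C)(C)C(C)(C)C)cc(C)c1CC[C@](C)(O)/C=C/c1cc(O[Si](C(C)C)(C(C)C)C(C)C)ccc1O[Si](C(C)C)(C(C)C)C(C)C
F9 | step 7 | 4-[(3S,4E)-5-[2,5-bis(triisopropylsilyloxy)phenyl]-3-hydroxy-3-methylpent-4-en-1-yl]-3,5-dimethylphenol | Cc1cc(O)cc(C)c1CC[C@](C)(O)/C=C/c1cc(O[Si](C(C)C)(C(C)C)C(C)C)ccc1O[Si](C(C)C)(C(C)C)C(C)C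
F10 | step 3 | (E)-4-[2,5-bis(triisopropylsilyloxy)phenyl]but-3-en-2-ol (racemate) | CC(O)/C=C/c1cc(O[Si](C(C)C)(C(C)C)C(C)C)ccc1O[Si](C(C)C)(C(C)C)C(C)C
F11 | step 3 | (2R,3E)-4-[2,5-bis(triisopropylsilyloxy)phenyl]but-3-en-2-yl acetate | C[C@@H](OC(C)=O)/C=C/c1cc(O[Si](C(C)C)(C(C)C)C(C)C)ccc1O[Si](C(C)C)(C(C)C)C(C)C
F12 | step 8 | 2-[(1E,3S)-3-hydroxy-3-methylpenta-1,4-dien-1-yl]benzene-1,4-diol | C=C[C@](C)(O)/C=C/c1cc(O)ccc1O
A1 | alternative 1 | 4-[4-(tert-butyldimethylsilyloxy)-2,6-dimethylphenyl]butan-2-one | CC(=O)CCc1c(C)cc(O[Si](C)(C)C(C)(C)C)cc1C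
A2 | alternative 1 | 2-ethynyl-1,4-bis(triisopropylsilyloxy)benzene | C#Cc1cc(O[Si](C(C)C)(C(C)C)C(C)C)ccc1O[Si](C(C)C)(C(C)C)C(C)C
A3 | alternative 2 | (2E)-5-[4-(tert-butyldimethylsilyloxy)-2,6-dimethylphenyl]-3-methylpent-2-en-1-ol | OC/C=C(\C)CCc1c(C)cc(O[Si](C)(C)C(C)(C)C)cc1C
A4 | alternative 2 | [(2S,3S)-3-{2-[4-(tert-butyldimethylsilyloxy)-2,6-dimethylphenyl]ethyl}-3-methyloxiran-2-yl]methanol | OC[C@@H]1O[C@@]1(C)CCc1c(C)cc(O[Si](C)(C)C(C)(C)C)cc1C
A5 | alternative 2 | (3S)-5-[4-(tert-butyldimethylsilyloxy)-2,6-dimethylphenyl]-3-methylpent-1-en-3-ol | C=C[C@@](C)(O)CCc1c(C)cc(O[Si](C)(C)C(C)(C)C)cc1C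
A6 | alternative 2 | 2-iodo-1,4-bis(triisopropylsilyloxy)benzene | Ic1cc(O[Si](C(C)C)(C(C)C)C(C)C)ccc1O[Si](C(C)C)(C(C)C)C(C)C
A7 | alternative 3 | 3-methylpenta-1,4-dien-3-ol | C=CC(C)(O)C=C
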